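**Retrosynthetic overview**
1. Target 28 ⇐ lactone 23: C13 enters last by aldol of the lactone enolate with CH2O (only the exo face is open), then acetate, desilylation, tiglate.
2. 23 ⇐ 18: ring D (γ-lactone) by exo reduction of the C8 ketone, C10 methyl by cuprate addition, ring C (tetrahydrofuran) by 5-exo opening of a 4α,5α-epoxide by the C11 hydroxyl, ring B (seven-membered) by ring-closing metathesis.
3. 15 ⇐ 13 (key step): dianionic Ireland–Claisen [3,3] rearrangement of a tertiary allylic (S)-malate ester makes C6–C7, sets C7 and moves the alkene to C4=C5.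
4. 13 ⇐ 5 + 11: ring A from (S)-4-silyloxycyclopentenone 5 (vinyl conjugate addition/CH2O trapping, methylenation, MeLi); 5 from L-threitol ditosylate 1 by FAMSO annulation.
5. Ring order A → B → C → D; absolute configuration comes from L-tartaric acid (C2, relayed to C1, C4, C5, C8, C10) and L-malic acid (C11, relayed to C7).

Assumption and convention: 1 and 11 are bought as such (catalogue compounds made from L-tartaric and L-malic acid); locants are guaiane numbers (ring A = C1–C5 with C15 on C4, ring B = C1, C5–C10 with C14 on C10, C11–C13 on C7), α is the face of H-1, TBSO = tert-butyldimethylsilyloxy; 10, 12, 13 and 14 are carried as carbinol-epimer mixtures (major epimer drawn) because that centre is erased in step 9.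

**Route**

Step 1
Reactants: 1 1,4-di-O-tosyl-2,3-O-isopropylidene-L-threitol
Product: 2 (3aS,6aS)-2,2-dimethyl-5-(methylsulfanyl)-5-(methylsulfinyl)tetrahydro-4H-cyclopenta[d][1,3]dioxole
Conditions: FAMSO (1.1 equiv), KH (2.3 equiv), THF, 0 °C → rt
Reagents that add atoms: methyl (methylsulfanyl)methyl sulfoxide (FAMSO), CSCS(C)=O
Why: Double SN2 alkylation of the FAMSO carbanion (an acyl-anion equivalent, Ogura-type annulation) closes the trans-fused cyclopentane; both stereocentres are those of L-threitol.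

Step 2
Reactants: 2 dithioacetal S-oxide
Product: 4 (S)-4-hydroxycyclopent-2-en-1-one, via acetonide ketone 3 (not isolated)
Conditions: 0.5 M H2SO4, THF, rt
Reagents that add atoms: water, O
Why: Acid hydrolysis of the dithioacetal S-oxide unmasks the ketone, and the strained β-alkoxy ketone undergoes β-elimination with loss of acetone, leaving one tartrate-derived carbinol centre.

Step 3
Reactants: 4 (S)-4-hydroxycyclopent-2-en-1-one
Product: 5 (S)-4-(TBSO)cyclopent-2-en-1-one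
Conditions: TBSCl, imidazole, DMF, 0 °C → rt
Reagents that add atoms: tert-butyldimethylsilyl chloride, CC(C)(C)[Si](C)(C)Cl
Why: Silylation of the secondary alcohol; the stereocentre is untouched.

Step 4
Reactants: 5 (S)-4-(TBSO)cyclopent-2-en-1-one
Product: 7 (2R,3S,4S)-4-(TBSO)-2-(hydroxymethyl)-3-vinylcyclopentan-1-one, via bromomagnesium enolate 6 (not isolated)
Conditions: CH2=CHMgBr (1.3 equiv), CuBr·SMe2 (10 mol%), THF, −78 °C; then CH2O (gas), −78 → −40 °C; aq. NH4Cl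
Reagents that add atoms: vinylmagnesium bromide, C=C[Mg]Br; formaldehyde, C=O
Why: Copper-catalysed conjugate addition puts the vinyl group anti to the silyloxy group (sets C1), and aldol trapping of the enolate with formaldehyde occurs anti to the new vinyl group (three-component coupling).

Step 5
Reactants: 7 hydroxymethyl ketone
Product: 9 (3S,4S)-4-(TBSO)-2-methylidene-3-vinylcyclopentan-1-one, via mesylate 8 (not isolated)
Conditions: MsCl, Et3N, CH2Cl2, 0 °C → rt (short reaction time)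
Reagents that add atoms: none
Why: Mesylation followed by E1cB elimination gives the exocyclic enone.

Step 6
Reactants: 9 α-methylene ketone
Product: 10 (1R,3S,4S)-4-(TBSO)-1-methyl-2-methylidene-3-vinylcyclopentan-1-ol
Conditions: MeLi, CeCl3, THF, −78 °C
Reagents that add atoms: methyllithium, [Li]C
Why: Organocerium (Imamoto) 1,2-addition to the enone carbonyl avoids enolisation and β-elimination of the silyloxy group; the new carbinol centre is erased in step 9.

Step 7
Reactants: 10 tertiary allylic alcohol; 11 (S)-2-(2,2-dimethyl-5-oxo-1,3-dioxolan-4-yl)acetic acid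
Product: 12 (1R,3S,4S)-4-(TBSO)-1-methyl-2-methylidene-3-vinylcyclopentyl 2-[(4S)-2,2-dimethyl-5-oxo-1,3-dioxolan-4-yl]acetate
Conditions: DCC, DMAP (0.3 equiv), CH2Cl2, 0 °C → rt
Reagents that add atoms: none
Why: Steglich esterification acylates the tertiary allylic alcohol with the free carboxyl group of 11; the dioxolanone is not opened.

Step 8
Reactants: 12 dioxolanone ester
Product: 13 1-methyl 4-[(1R,3S,4S)-4-(TBSO)-1-methyl-2-methylidene-3-vinylcyclopentyl] (2S)-2-hydroxybutanedioate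
Conditions: K2CO3 (0.2 equiv), MeOH, 0 °C
Reagents that add atoms: methanol, CO
Why: Base-catalysed methanolysis (transesterification) of the activated dioxolanone carbonyl releases acetone and the free C11 hydroxyl; the hindered tertiary ester survives.

Step 9
Reactants: 13 tertiary allylic (S)-malate ester
Product: 15 (2R,3S)-2-{[(4S,5S)-4-(TBSO)-2-methyl-5-vinylcyclopent-1-en-1-yl]methyl}-3-hydroxy-4-methoxy-4-oxobutanoic acid, via dilithium alkoxide enolate 14 (not isolated)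
Conditions: LiN(iPr)2 (2.4 equiv), THF, −78 °C → rt; then 1 M HCl
Reagents that add atoms: none
Why: Dianionic Ireland–Claisen [3,3]-sigmatropic rearrangement: the chelated alkoxide–enolate receives the allyl terminus C6 anti to the C11 alkoxide (Fráter–Seebach sense), forming C6–C7, setting C7 and converting the tertiary carbinol into the C4=C5 alkene, so both carbinol epimers converge.

Step 10
Reactants: 15 acid
Product: 16 methyl (2S,3R)-3-{[(4S,5S)-4-(TBSO)-2-methyl-5-vinylcyclopent-1-en-1-yl]methyl}-2-hydroxy-4-[methoxy(methyl)amino]-4-oxobutanoate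
Conditions: MeNHOMe·HCl, EDC·HCl, N-methylmorpholine, CH2Cl2, 0 °C → rt
Reagents that add atoms: N,O-dimethylhydroxylamine hydrochloride, CNOC.Cl
Why: Carbodiimide amide coupling converts only the free acid into the Weinreb amide.

Step 11
Reactants: 16 Weinreb amide
Product: 17 methyl (2S,3R)-3-{[(4S,5S)-4-(TBSO)-2-methyl-5-vinylcyclopent-1-en-1-yl]methyl}-2-hydroxy-4-oxohex-5-enoate
Conditions: CH2=CHMgBr (3.5 equiv), THF, −78 → −20 °C; cold aq. citric acid
Reagents that add atoms: vinylmagnesium bromide, C=C[Mg]Br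
Why: Weinreb ketone synthesis: the Grignard reagent adds once via the stable magnesium chelate, while the methyl ester is deactivated by the adjacent magnesium alkoxide.

Step 12
Reactants: 17 vinyl ketone
Product: 18 methyl (11S)-2α-(TBSO)-11-hydroxy-8-oxo-13,14-dinor-1αH,7αH-guaia-4,9-dien-12-oate
Conditions: second-generation Grubbs catalyst (5 mol%), CH2Cl2 (0.002 M), 40 °C
Reagents that add atoms: none
Why: Ring-closing metathesis between the enone vinyl group and the C1 vinyl group closes ring B as the cis-cycloheptenone; the tetrasubstituted alkene does not take part.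

Step 13
Reactants: 18 bicyclic dienone
Product: 20 methyl (11S)-2α-(TBSO)-5β,11-epoxy-4α-hydroxy-8-oxo-13,14-dinor-1αH,7αH-guai-9-en-12-oate, via 4α,5α-epoxide 19 (not isolated)
Conditions: mCPBA (1.1 equiv), NaHCO3, CH2Cl2, 0 °C; then PPTS (10 mol%), rt
Reagents that add atoms: 3-chloroperoxybenzoic acid, OOC(=O)c1cccc(Cl)c1
Why: Prilezhaev epoxidation of the electron-rich C4=C5 alkene from the convex α face (anti to the β C1–C10 bond and C7 side chain), then 5-exo-tet SN2 opening at C5 by the C11 hydroxyl with inversion gives the 5β ether and the 4α tertiary alcohol; a β-epoxide cannot be reached by this hydroxyl.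

Step 14
Reactants: 20 oxa-bridged enone
Product: 21 methyl (11S)-2α-(TBSO)-5β,11-epoxy-4α-hydroxy-8-oxo-13-nor-1αH,7αH,10βH-guaian-12-oate
Conditions: Me2CuLi (4 equiv), Et2O, −78 → −40 °C; aq. NH4Cl at −78 °C
Reagents that add atoms: lithium dimethylcuprate, [Li+].C[Cu-]C
Why: Gilman conjugate addition; the methyl group enters C10 from the exo α face of the oxabicyclo[4.2.1]nonenone, opposite the ether bridge and syn to H-1.

Step 15
Reactants: 21 ketone
Product: 23 (11S)-2α-(TBSO)-5β,11-epoxy-4α-hydroxy-13-nor-1αH,7αH,8αH,10βH-guaian-12,8β-olide, via 8β-hydroxy ester 22 (not isolated)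
Conditions: NaBH4, CeCl3·7H2O, MeOH, −78 °C; then PPTS (cat.), CH2Cl2, rt
Reagents that add atoms: none
Why: Luche-type hydride delivery from the exo α face gives the 8β alcohol, which is cis to the C12 ester and closes ring D by lactonisation.

Step 16
Reactants: 23 lactone
Product: 25 (11R)-2α-(TBSO)-5β,11-epoxy-4α,13-dihydroxy-1αH,7αH,8αH,10βH-guaian-12,8β-olide, via lithium lactone enolate 24 (not isolated)
Conditions: LiN(iPr)2 (3 equiv), THF, −78 °C; CH2O (gas), −78 °C; aq. NH4Cl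
Reagents that add atoms: formaldehyde, C=O
Why: Aldol reaction of the lactone enolate with formaldehyde; C11 is held in rings C and D, so the hydroxymethyl group can only enter from the exo face (overall retention at C11).

Step 17
Reactants: 25 diol
Product: 26 (11R)-13-acetoxy-2α-(TBSO)-5β,11-epoxy-4α-hydroxy-1αH,7αH,8αH,10βH-guaian-12,8β-olide
Conditions: Ac2O, pyridine, CH2Cl2, 0 °C → rt
Reagents that add atoms: acetic anhydride, CC(=O)OC(C)=O
Why: Acylation of the primary C13 hydroxyl; the tertiary C4 hydroxyl does not react without DMAP.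

Step 18
Reactants: 26 silyl ether
Product: 27 (11R)-13-acetoxy-5β,11-epoxy-2α,4α-dihydroxy-1αH,7αH,8αH,10βH-guaian-12,8β-olide
Conditions: HF·pyridine, THF, 0 °C → rt
Reagents that add atoms: none
Why: Fluoride-mediated cleavage of the secondary silyl ether; acetate, lactone and tertiary alcohol are stable to buffered HF.

Step 19
Reactants: 27 diol
Product: 28 CNP0112086.1 (13-acetoxy-5β,11-epoxy-4α-hydroxy-2α-tigloyloxy-1αH,7αH,8αH,10βH-guaian-12,8β-olide)
Conditions: tiglic acid, DCC, DMAP (cat.), CH2Cl2, rt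
Reagents that add atoms: tiglic acid, C/C=C(\C)C(=O)O
Why: Steglich esterification of the secondary 2α-hydroxyl; the tertiary hydroxyl is too hindered and the (E)-geometry of the acid is retained.

**Compound list**

1 | 1,4-di-O-tosyl-2,3-O-isopropylidene-L-threitol, [(4S,5S)-2,2-dimethyl-1,3-dioxolane-4,5-diyl]bis(methylene) bis(4-methylbenzenesulfonate) | CC1(C)O[C@@H](COS(=O)(=O)c2ccc(C)cc2)[C@H](COS(=O)(=O)c2ccc(C)cc2)O1 | starting material
2 | (3aS,6aS)-2,2-dimethyl-5-(methylsulfanyl)-5-(methylsulfinyl)tetrahydro-4H-cyclopenta[d][1,3]dioxole (trans-fused, sulfoxide epimers) | CC1(C)O[C@H]2CC(SC)(S(C)=O)C[C@@H]2O1 | intermediate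
3 | (3aS,6aS)-2,2-dimethyltetrahydro-4H-cyclopenta[d][1,3]dioxol-5-one | CC1(C)O[C@H]2CC(=O)C[C@@H]2O1 | intermediate (not isolated)
4 | (S)-4-hydroxycyclopent-2-en-1-one | O[C@H]1CC(=O)C=C1 | intermediate
5 | (S)-4-(tert-butyldimethylsilyloxy)cyclopent-2-en-1-one | CC(C)(C)[Si](C)(C)O[C@H]1CC(=O)C=C1 | intermediate
6 | bromomagnesium (3S,4S)-4-(TBSO)-3-vinylcyclopent-1-en-1-olate | CC(C)(C)[Si](C)(C)O[C@H]1CC(O[Mg]Br)=C[C@@H]1C=C | intermediate (not isolated)
7 | (2R,3S,4S)-4-(TBSO)-2-(hydroxymethyl)-3-vinylcyclopentan-1-one | CC(C)(C)[Si](C)(C)O[C@H]1CC(=O)[C@@H](CO)[C@@H]1C=C | intermediate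
8 | [(1R,2S,3S)-3-(TBSO)-5-oxo-2-vinylcyclopentyl]methyl methanesulfonate | CC(C)(C)[Si](C)(C)O[C@H]1CC(=O)[C@@H](COS(C)(=O)=O)[C@@H]1C=C | intermediate (not isolated)
9 | (3S,4S)-4-(TBSO)-2-methylidene-3-vinylcyclopentan-1-one | CC(C)(C)[Si](C)(C)O[C@H]1CC(=O)C(=C)[C@@H]1C=C | intermediate
10 | (1R,3S,4S)-4-(TBSO)-1-methyl-2-methylidene-3-vinylcyclopentan-1-ol (major C1 epimer drawn) | CC(C)(C)[Si](C)(C)O[C@H]1C[C@@](C)(O)C(=C)[C@@H]1C=C | intermediate
11 | (S)-2-(2,2-dimethyl-5-oxo-1,3-dioxolan-4-yl)acetic acid (L-malic acid acetonide) | OC(=O)C[C@@H]1OC(C)(C)OC1=O | starting material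
12 | (1R,3S,4S)-4-(TBSO)-1-methyl-2-methylidene-3-vinylcyclopentyl 2-[(4S)-2,2-dimethyl-5-oxo-1,3-dioxolan-4-yl]acetate | CC(C)(C)[Si](C)(C)O[C@H]1C[C@@](C)(OC(=O)C[C@@H]2OC(C)(C)OC2=O)C(=C)[C@@H]1C=C | intermediate
13 | 1-methyl 4-[(1R,3S,4S)-4-(TBSO)-1-methyl-2-methylidene-3-vinylcyclopentyl] (2S)-2-hydroxybutanedioate | CC(C)(C)[Si](C)(C)O[C@H]1C[C@@](C)(OC(=O)C[C@H](O)C(=O)OC)C(=C)[C@@H]1C=C | intermediate
14 | dilithium alkoxide–ester enolate of 13 | [Li+].[Li+].CC(C)(C)[Si](C)(C)O[C@H]1C[C@@](C)(OC([O-])=C[C@H]([O-])C(=O)OC)C(=C)[C@@H]1C=C | intermediate (not isolated)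
15 | (2R,3S)-2-{[(4S,5S)-4-(TBSO)-2-methyl-5-vinylcyclopent-1-en-1-yl]methyl}-3-hydroxy-4-methoxy-4-oxobutanoic acid | CC(C)(C)[Si](C)(C)O[C@H]1CC(C)=C(C[C@H]([C@H](O)C(=O)OC)C(=O)O)[C@@H]1C=C | intermediate
16 | methyl (2S,3R)-3-{[(4S,5S)-4-(TBSO)-2-methyl-5-vinylcyclopent-1-en-1-yl]methyl}-2-hydroxy-4-[methoxy(methyl)amino]-4-oxobutanoate | CC(C)(C)[Si](C)(C)O[C@H]1CC(C)=C(C[C@H]([C@H](O)C(=O)OC)C(=O)N(C)OC)[C@@H]1C=C | intermediate
17 | methyl (2S,3R)-3-{[(4S,5S)-4-(TBSO)-2-methyl-5-vinylcyclopent-1-en-1-yl]methyl}-2-hydroxy-4-oxohex-5-enoate | CC(C)(C)[Si](C)(C)O[C@H]1CC(C)=C(C[C@H]([C@H](O)C(=O)OC)C(=O)C=C)[C@@H]1C=C | intermediate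
18 | methyl (11S)-2α-(TBSO)-11-hydroxy-8-oxo-13,14-dinor-1αH,7αH-guaia-4,9-dien-12-oate | CC(C)(C)[Si](C)(C)O[C@H]1CC(C)=C2C[C@H]([C@H](O)C(=O)OC)C(=O)/C=C\[C@H]12 | intermediate
19 | methyl (11S)-2α-(TBSO)-4α,5α-epoxy-11-hydroxy-8-oxo-13,14-dinor-1αH,7αH-guai-9-en-12-oate | CC(C)(C)[Si](C)(C)O[C@H]1C[C@@]3(C)O[C@]32C[C@H]([C@H](O)C(=O)OC)C(=O)/C=C\[C@H]12 | intermediate (not isolated)
20 | methyl (11S)-2α-(TBSO)-5β,11-epoxy-4α-hydroxy-8-oxo-13,14-dinor-1αH,7αH-guai-9-en-12-oate | CC(C)(C)[Si](C)(C)O[C@H]1C[C@@](C)(O)[C@@]23C[C@@H](C(=O)/C=C\[C@H]12)[C@H](O3)C(=O)OC | intermediate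
21 | methyl (11S)-2α-(TBSO)-5β,11-epoxy-4α-hydroxy-8-oxo-13-nor-1αH,7αH,10βH-guaian-12-oate | CC(C)(C)[Si](C)(C)O[C@H]1C[C@@](C)(O)[C@@]23C[C@@H](C(=O)C[C@@H](C)[C@H]12)[C@H](O3)C(=O)OC | intermediate
22 | methyl (11S)-2α-(TBSO)-5β,11-epoxy-4α,8β-dihydroxy-13-nor-1αH,7αH,10βH-guaian-12-oate | CC(C)(C)[Si](C)(C)O[C@H]1C[C@@](C)(O)[C@@]23C[C@@H]([C@H](O)C[C@@H](C)[C@H]12)[C@H](O3)C(=O)OC | intermediate (not isolated)
23 | (11S)-2α-(TBSO)-5β,11-epoxy-4α-hydroxy-13-nor-1αH,7αH,8αH,10βH-guaian-12,8β-olide | CC(C)(C)[Si](C)(C)O[C@H]1C[C@@](C)(O)[C@@]23C[C@H]4[C@@H](C[C@@H](C)[C@H]12)OC(=O)[C@H]4O3 | intermediate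
24 | dilithium C4-alkoxide lactone enolate of 23 | [Li+].[Li+].CC(C)(C)[Si](C)(C)O[C@H]1C[C@@](C)([O-])[C@@]23C[C@H]4[C@@H](C[C@@H](C)[C@H]12)OC([O-])=C4O3 | intermediate (not isolated)
25 | (11R)-2α-(TBSO)-5β,11-epoxy-4α,13-dihydroxy-1αH,7αH,8αH,10βH-guaian-12,8β-olide | CC(C)(C)[Si](C)(C)O[C@H]1C[C@@](C)(O)[C@@]23C[C@H]4[C@@H](C[C@@H](C)[C@H]12)OC(=O)[C@@]4(CO)O3 | intermediate
26 | (11R)-13-acetoxy-2α-(TBSO)-5β,11-epoxy-4α-hydroxy-1αH,7αH,8αH,10βH-guaian-12,8β-olide | CC(C)(C)[Si](C)(C)O[C@H]1C[C@@](C)(O)[C@@]23C[C@H]4[C@@H](C[C@@H](C)[C@H]12)OC(=O)[C@@]4(COC(C)=O)O3 | intermediate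
27 | (11R)-13-acetoxy-5β,11-epoxy-2α,4α-dihydroxy-1αH,7αH,8αH,10βH-guaian-12,8β-olide | O[C@H]1C[C@@](C)(O)[C@@]23C[C@H]4[C@@H](C[C@@H](C)[C@H]12)OC(=O)[C@@]4(COC(C)=O)O3 | intermediate
28 | CNP0112086.1, (1R,2S,4R,5R,7S,8R,10R,11R)-13-acetoxy-5β,11-epoxy-4α-hydroxy-2α-[(E)-2-methylbut-2-enoyloxy]guaian-12,8β-olide | C/C=C(\C)C(=O)O[C@H]1C[C@@](C)(O)[C@@]23C[C@H]4[C@@H](C[C@@H](C)[C@H]12)OC(=O)[C@@]4(COC(C)=O)O3 | target

**Totals**

Total step count: 19. Longest linear sequence: 19 steps (1 → 28); 11 enters as bought in step 7.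

**Three steps most likely to fail, with fallbacks**

First, step 9, the dianionic Ireland–Claisen rearrangement: the enolate of the tertiary ester may fragment before it rearranges, or the anti selectivity at C7 may be poor. The fallback makes the same C6–C7 bond by intermolecular Fráter–Seebach alkylation; it sets out from 10 and comes back to the route at 15. PBr3 (pyridine, Et2O, −30 °C) converts 10 with allylic transposition into the primary bromide tert-butyl{[(1S,2S)-3-(bromomethyl)-4-methyl-2-vinylcyclopent-3-en-1-yl]oxy}dimethylsilane F1. Acid 11 is alkylated (allyl bromide, K2CO3, DMF) to allyl 2-[(4S)-2,2-dimethyl-5-oxo-1,3-dioxolan-4-yl]acetate F2 and opened with K2CO3/MeOH to 4-allyl 1-methyl (2S)-2-hydroxybutanedioate F3. Its dianion (LiN(iPr)2, 2.2 equiv, THF, −78 → −10 °C) is alkylated by F1 anti to the alkoxide to give 1-allyl 4-methyl (2R,3S)-2-{[(4S,5S)-4-(TBSO)-2-methyl-5-vinylcyclopent-1-en-1-yl]methyl}-3-hydroxybutanedioate F4, and Pd(PPh3)4 with morpholine removes the allyl ester to give 15.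

Second, step 11, the vinyl Grignard addition: the α-hydroxy methyl ester may also be attacked, and the vinyl ketone may add the released amine. The fallback replaces the Grignard addition by a palladium-catalysed cross-coupling that tolerates esters; it sets out from 15 and comes back at 17. EDC·HCl, EtSH and DMAP give the thioester methyl (2S,3R)-3-{[(4S,5S)-4-(TBSO)-2-methyl-5-vinylcyclopent-1-en-1-yl]methyl}-4-(ethylsulfanyl)-2-hydroxy-4-oxobutanoate F5, which in a Fukuyama coupling (CH2=CHZnBr, PdCl2(PPh3)2, THF, rt) gives 17.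

Third, step 13, the epoxidation and ring C closure: the 2α-silyloxy group may erode the α-face preference, and a β-epoxide cannot cyclise. The fallback uses hydroxyl-directed (Henbest) epoxidation instead of steric control; it sets out from 18 and comes back at 20. HF·pyridine gives methyl (11S)-2α,11-dihydroxy-8-oxo-13,14-dinor-1αH,7αH-guaia-4,9-dien-12-oate F6, whose free 2α-hydroxyl directs mCPBA to the α face. PPTS then closes the ether to methyl (11S)-5β,11-epoxy-2α,4α-dihydroxy-8-oxo-13,14-dinor-1αH,7αH-guai-9-en-12-oate F7, and TBSCl/imidazole silylates only the secondary hydroxyl to give 20.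

**Further compounds**

F1 | step 9 | tert-butyl{[(1S,2S)-3-(bromomethyl)-4-methyl-2-vinylcyclopent-3-en-1-yl]oxy}dimethylsilane | CC(C)(C)[Si](C)(C)O[C@H]1CC(C)=C(CBr)[C@@H]1C=C
F2 | step 9 | allyl 2-[(4S)-2,2-dimethyl-5-oxo-1,3-dioxolan-4-yl]acetate | C=CCOC(=O)C[C@@H]1OC(C)(C)OC1=O
F3 | step 9 | 4-allyl 1-methyl (2S)-2-hydroxybutanedioate | COC(=O)[C@@H](O)CC(=O)OCC=C
F4 | step 9 | 1-allyl 4-methyl (2R,3S)-2-{[(4S,5S)-4-(TBSO)-2-methyl-5-vinylcyclopent-1-en-1-yl]methyl}-3-hydroxybutanedioate | CC(C)(C)[Si](C)(C)O[C@H]1CC(C)=C(C[C@H]([C@H](O)C(=O)OC)C(=O)OCC=C)[C@@H]1C=C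
F5 | step 11 | methyl (2S,3R)-3-{[(4S,5S)-4-(TBSO)-2-methyl-5-vinylcyclopent-1-en-1-yl]methyl}-4-(ethylsulfanyl)-2-hydroxy-4-oxobutanoate | CC(C)(C)[Si](C)(C)O[C@H]1CC(C)=C(C[C@H]([C@H](O)C(=O)OC)C(=O)SCC)[C@@H]1C=C
F6 | step 13 | methyl (11S)-2α,11-dihydroxy-8-oxo-13,14-dinor-1αH,7αH-guaia-4,9-dien-12-oate | O[C@H]1CC(C)=C2C[C@H]([C@H](O)C(=O)OC)C(=O)/C=C\[C@H]12
F7 | step 13 | methyl (11S)-5β,11-epoxy-2α,4α-dihydroxy-8-oxo-13,14-dinor-1αH,7αH-guai-9-en-12-oate | O[C@H]1C[C@@](C)(O)[C@@]23C[C@@H](C(=O)/C=C\[C@H]12)[C@H](O3)C(=O)OC
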